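**Retrosynthetic overview**
1. Target 23 ⇒ late angeloylation of the C1 hydroxyl of bicyclic diol 20; benzoate and acetate are already in place.
2. Seven-membered ring ⇒ ring-closing metathesis (C3=C4) of a trans-1,2-disubstituted cyclopentane; C1–C2 ⇒ chelation-controlled methallylation of a C1 aldehyde.
3. C9 carbinol ⇒ isopropyl Grignard addition to a cyclopentanone; C7 acetate ⇒ hydride reduction of the enone-derived ketone.
4. Key step: C1–C10 ⇒ conjugate addition of 2-lithio-1,3-dithiane (formyl anion) to enone 3, with the enolate taken on in the same flask to C5–C6 by aldol with acrolein (sets C10, C6, C5).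
5. Ring order: the five-membered ring is bought as (R)-4-silyloxycyclopentenone 1; the seven-membered ring is closed last.

Locants used below are those of the target's ring carbons: C1 CH–O-angeloyl, C2 CH2, C3 C–CH3, C4 =CH, C5 CH–OBz, C6 C–CH3, C7 CH–OAc, C8 CH2, C9 C(OH)i-Pr, C10 ring-fusion CH; α is the face of the C6 methyl, β the face of H10. TBS = tert-butyldimethylsilyl.

**Step 1**
Reactants: 1 (4R)-4-[(tert-butyldimethylsilyl)oxy]cyclopent-2-en-1-one
Product: 2 (4R)-4-[(tert-butyldimethylsilyl)oxy]-2-iodocyclopent-2-en-1-one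
Conditions: I2, pyridine, CH2Cl2, 0 °C to rt
Reagents that add atoms: iodine, II
Why: Johnson-type α-iodination of the enone (pyridine adds 1,4, the enolate is iodinated, pyridine is eliminated), which leaves the C9 stereocentre untouched.

**Step 2**
Reactants: 2 (4R)-4-[(tert-butyldimethylsilyl)oxy]-2-iodocyclopent-2-en-1-one
Product: 3 (4R)-4-[(tert-butyldimethylsilyl)oxy]-2-methylcyclopent-2-en-1-one
Conditions: Me4Sn, Pd2(dba)3 (2.5 mol%), AsPh3, CuI, NMP, 80 °C
Reagents that add atoms: tetramethylstannane, C[Sn](C)(C)C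
Why: Stille cross-coupling of the α-iodoenone under neutral conditions installs the future C6 methyl without β-elimination of the silyloxy group.

**Step 3 (key step)**
Reactants: 3 (4R)-4-[(tert-butyldimethylsilyl)oxy]-2-methylcyclopent-2-en-1-one; 4 1,3-dithiane; 5 acrolein (prop-2-enal)
Product: 10 (1S)-1-[(1S,2R,3R)-3-[(tert-butyldimethylsilyl)oxy]-2-(1,3-dithian-2-yl)-1-methyl-5-oxocyclopentyl]prop-2-en-1-yl benzoate, via 2-lithio-1,3-dithiane 6 (not isolated), via lithium enolate 7 (not isolated), via chlorozinc enolate 8 (not isolated), via chlorozinc aldolate 9 (not isolated)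
Conditions: 4, n-BuLi, THF, −30 °C; HMPA (2 equiv), −78 °C, then 3; ZnCl2; 5, −78 °C; BzCl, DMAP (cat.), −78 to 0 °C
Reagents that add atoms: benzoyl chloride, O=C(Cl)c1ccccc1
Why: Corey–Seebach umpolung in a three-component Michael–aldol coupling: the solvent-separated lithiodithiane adds 1,4 as a formyl anion to C10 anti to the β C9 silyloxy group, the regiodefined zinc enolate adds to acrolein on the face anti to the new α dithianyl group through a Zimmerman–Traxler chair with vinyl equatorial (C6 quaternary with methyl α, C5 S), and the aldolate is benzoylated before retro-aldol can occur.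

**Step 4**
Reactants: 10 (1S)-1-[(1S,2R,3R)-3-[(tert-butyldimethylsilyl)oxy]-2-(1,3-dithian-2-yl)-1-methyl-5-oxocyclopentyl]prop-2-en-1-yl benzoate
Product: 12 (1S)-1-[(1R,2R,3R,5S)-5-(acetyloxy)-3-[(tert-butyldimethylsilyl)oxy]-2-(1,3-dithian-2-yl)-1-methylcyclopentyl]prop-2-en-1-yl benzoate, via lithium alkoxide 11 (not isolated)
Conditions: LiBH(s-Bu)3, THF, −78 °C; then Ac2O, DMAP (cat.), −78 to 0 °C
Reagents that add atoms: acetic anhydride, CC(=O)OC(C)=O
Why: Substrate-controlled ketone reduction in which the bulky hydride attacks C7 from the α face, opposite both the larger C6 substituent (the benzoyloxyallyl arm) and the C9 silyloxy group (the sense seen in prostaglandin E-to-F reductions), giving the β C7 oxygen, which is acetylated in the flask.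

**Step 5**
Reactants: 12 (1S)-1-[(1R,2R,3R,5S)-5-(acetyloxy)-3-[(tert-butyldimethylsilyl)oxy]-2-(1,3-dithian-2-yl)-1-methylcyclopentyl]prop-2-en-1-yl benzoate
Product: 13 (1S)-1-[(1R,2R,3R,5S)-5-(acetyloxy)-2-(1,3-dithian-2-yl)-3-hydroxy-1-methylcyclopentyl]prop-2-en-1-yl benzoate
Conditions: HF·pyridine, pyridine, THF, 0 °C to rt
Reagents that add atoms: none
Why: Fluoride desilylation of the secondary silyl ether under buffered conditions that leave both esters and the dithiane intact.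

**Step 6**
Reactants: 13 (1S)-1-[(1R,2R,3R,5S)-5-(acetyloxy)-2-(1,3-dithian-2-yl)-3-hydroxy-1-methylcyclopentyl]prop-2-en-1-yl benzoate
Product: 14 (1S)-1-[(1R,2R,5S)-5-(acetyloxy)-2-(1,3-dithian-2-yl)-1-methyl-3-oxocyclopentyl]prop-2-en-1-yl benzoate
Conditions: Dess–Martin periodinane, CH2Cl2 (dry), 0 °C to rt
Reagents that add atoms: none
Why: Dess–Martin oxidation of the secondary alcohol under non-basic conditions avoids E1cB loss of the β-acetoxy group and, in dry solvent, is faster than attack on the dithiane.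

**Step 7**
Reactants: 14 (1S)-1-[(1R,2R,5S)-5-(acetyloxy)-2-(1,3-dithian-2-yl)-1-methyl-3-oxocyclopentyl]prop-2-en-1-yl benzoate
Product: 15 (1S)-1-[(1R,2R,3R,5S)-5-(acetyloxy)-2-(1,3-dithian-2-yl)-3-hydroxy-1-methyl-3-(propan-2-yl)cyclopentyl]prop-2-en-1-yl benzoate
Conditions: i-PrMgCl, LaCl3·2LiCl, THF, −78 to −40 °C
Reagents that add atoms: isopropylmagnesium chloride, CC(C)[Mg]Cl
Why: Lanthanum-promoted Grignard 1,2-addition to the ketone outruns ester attack and enolisation, and isopropyl enters on the β face anti to the adjacent α dithianyl group, so the tertiary hydroxyl is α and cis to C1.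

**Step 8**
Reactants: 15 (1S)-1-[(1R,2R,3R,5S)-5-(acetyloxy)-2-(1,3-dithian-2-yl)-3-hydroxy-1-methyl-3-(propan-2-yl)cyclopentyl]prop-2-en-1-yl benzoate
Product: 16 (1S)-1-[(1R,2R,3R,5S)-5-(acetyloxy)-2-formyl-3-hydroxy-1-methyl-3-(propan-2-yl)cyclopentyl]prop-2-en-1-yl benzoate
Conditions: PhI(OCOCF3)2, MeCN/H2O (9:1), 0 °C, 10 min; used crude
Reagents that add atoms: water, O
Why: Oxidative dithiane hydrolysis (Stork–Zhao conditions) is fast at 0 °C and spares the alkene, the esters and the tertiary alcohol.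

**Step 9**
Reactants: 16 (1S)-1-[(1R,2R,3R,5S)-5-(acetyloxy)-2-formyl-3-hydroxy-1-methyl-3-(propan-2-yl)cyclopentyl]prop-2-en-1-yl benzoate; 17 3-bromo-2-methylprop-1-ene (methallyl bromide)
Product: 19 (1S)-1-[(1R,2S,3R,5S)-5-(acetyloxy)-3-hydroxy-2-[(1S)-1-hydroxy-3-methylbut-3-en-1-yl]-1-methyl-3-(propan-2-yl)cyclopentyl]prop-2-en-1-yl benzoate, via methallylindium dibromide 18 (not isolated)
Conditions: In powder, THF/H2O (1:1), rt
Reagents that add atoms: none
Why: Indium-mediated Barbier allylation in water: indium bridges the cis C9 hydroxyl and the aldehyde oxygen (Cram chelate), and the methallyl group adds to the exposed face of this bicyclic chelate, away from the C6 methyl, giving the 1,3-anti (1S) carbinol.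

**Step 10**
Reactants: 19 (1S)-1-[(1R,2S,3R,5S)-5-(acetyloxy)-3-hydroxy-2-[(1S)-1-hydroxy-3-methylbut-3-en-1-yl]-1-methyl-3-(propan-2-yl)cyclopentyl]prop-2-en-1-yl benzoate
Product: 20 (1S,3R,3aS,4S,8S,8aR)-1-(acetyloxy)-3,4-dihydroxy-6,8a-dimethyl-3-(propan-2-yl)-1,2,3,3a,4,5,8,8a-octahydroazulen-8-yl benzoate
Conditions: second-generation Grubbs catalyst RuCl2(=CHPh)(H2IMes)(PCy3) (5 mol%), CH2Cl2 (0.005 M), 40 °C
Reagents that add atoms: none
Why: Ring-closing metathesis between the vinyl group and the 1,1-disubstituted methallyl alkene closes the trans-fused seven-membered ring with the trisubstituted C3=C4 bond and releases ethene; no stereocentre is touched.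

**Step 11**
Reactants: 20 (1S,3R,3aS,4S,8S,8aR)-1-(acetyloxy)-3,4-dihydroxy-6,8a-dimethyl-3-(propan-2-yl)-1,2,3,3a,4,5,8,8a-octahydroazulen-8-yl benzoate; 21 angelic acid, (2Z)-2-methylbut-2-enoic acid
Product: 23 (1S,3R,3aS,4S,8S,8aR)-1-(acetyloxy)-8-(benzoyloxy)-3-hydroxy-6,8a-dimethyl-3-(propan-2-yl)-1,2,3,3a,4,5,8,8a-octahydroazulen-4-yl (2Z)-2-methylbut-2-enoate, via mixed anhydride 22 (not isolated)
Conditions: 21, 2,4,6-trichlorobenzoyl chloride, Et3N, toluene, rt; then 20, toluene, 80 °C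
Reagents that add atoms: none
Why: Yamaguchi-type esterification through the mixed 2,4,6-trichlorobenzoic anhydride without nucleophilic catalyst acylates the only secondary hydroxyl and keeps the Z (angelate) geometry, while the tertiary hydroxyl does not react.

**Compound list**
1 | (4R)-4-[(tert-butyldimethylsilyl)oxy]cyclopent-2-en-1-one | O=C1C=C[C@H](O[Si](C)(C)C(C)(C)C)C1 | starting material
2 | (4R)-4-[(tert-butyldimethylsilyl)oxy]-2-iodocyclopent-2-en-1-one | O=C1C(I)=C[C@H](O[Si](C)(C)C(C)(C)C)C1 | intermediate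
3 | (4R)-4-[(tert-butyldimethylsilyl)oxy]-2-methylcyclopent-2-en-1-one | O=C1C(C)=C[C@H](O[Si](C)(C)C(C)(C)C)C1 | intermediate
4 | 1,3-dithiane | C1CSCSC1 | starting material
5 | acrolein (prop-2-enal) | C=CC=O | starting material
6 | 2-lithio-1,3-dithiane | [Li]C1SCCCS1 | intermediate
7 | lithium (3R,4R)-4-[(tert-butyldimethylsilyl)oxy]-3-(1,3-dithian-2-yl)-2-methylcyclopent-1-en-1-olate | [Li]OC1=C(C)[C@@H](C2SCCCS2)[C@H](O[Si](C)(C)C(C)(C)C)C1 | intermediate
8 | chlorozinc (3R,4R)-4-[(tert-butyldimethylsilyl)oxy]-3-(1,3-dithian-2-yl)-2-methylcyclopent-1-en-1-olate | Cl[Zn]OC1=C(C)[C@@H](C2SCCCS2)[C@H](O[Si](C)(C)C(C)(C)C)C1 | intermediate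
9 | chlorozinc (1S)-1-[(1S,2R,3R)-3-[(tert-butyldimethylsilyl)oxy]-2-(1,3-dithian-2-yl)-1-methyl-5-oxocyclopentyl]prop-2-en-1-olate | C=C[C@H](O[Zn]Cl)[C@@]1(C)C(=O)C[C@@H](O[Si](C)(C)C(C)(C)C)[C@@H]1C2SCCCS2 | intermediate
10 | (1S)-1-[(1S,2R,3R)-3-[(tert-butyldimethylsilyl)oxy]-2-(1,3-dithian-2-yl)-1-methyl-5-oxocyclopentyl]prop-2-en-1-yl benzoate | C=C[C@H](OC(=O)c1ccccc1)[C@@]2(C)C(=O)C[C@@H](O[Si](C)(C)C(C)(C)C)[C@@H]2C3SCCCS3 | intermediate
11 | lithium (1S,2R,3R,4R)-2-[(1S)-1-(benzoyloxy)prop-2-en-1-yl]-4-[(tert-butyldimethylsilyl)oxy]-3-(1,3-dithian-2-yl)-2-methylcyclopentan-1-olate | C=C[C@H](OC(=O)c1ccccc1)[C@@]2(C)[C@@H](O[Li])C[C@@H](O[Si](C)(C)C(C)(C)C)[C@@H]2C3SCCCS3 | intermediate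
12 | (1S)-1-[(1R,2R,3R,5S)-5-(acetyloxy)-3-[(tert-butyldimethylsilyl)oxy]-2-(1,3-dithian-2-yl)-1-methylcyclopentyl]prop-2-en-1-yl benzoate | C=C[C@H](OC(=O)c1ccccc1)[C@@]2(C)[C@@H](OC(C)=O)C[C@@H](O[Si](C)(C)C(C)(C)C)[C@@H]2C3SCCCS3 | intermediate
13 | (1S)-1-[(1R,2R,3R,5S)-5-(acetyloxy)-2-(1,3-dithian-2-yl)-3-hydroxy-1-methylcyclopentyl]prop-2-en-1-yl benzoate | C=C[C@H](OC(=O)c1ccccc1)[C@@]2(C)[C@@H](OC(C)=O)C[C@@H](O)[C@@H]2C3SCCCS3 | intermediate
14 | (1S)-1-[(1R,2R,5S)-5-(acetyloxy)-2-(1,3-dithian-2-yl)-1-methyl-3-oxocyclopentyl]prop-2-en-1-yl benzoate | C=C[C@H](OC(=O)c1ccccc1)[C@@]2(C)[C@@H](OC(C)=O)CC(=O)[C@@H]2C3SCCCS3 | intermediate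
15 | (1S)-1-[(1R,2R,3R,5S)-5-(acetyloxy)-2-(1,3-dithian-2-yl)-3-hydroxy-1-methyl-3-(propan-2-yl)cyclopentyl]prop-2-en-1-yl benzoate | C=C[C@H](OC(=O)c1ccccc1)[C@@]2(C)[C@@H](OC(C)=O)C[C@@](O)(C(C)C)[C@@H]2C3SCCCS3 | intermediate
16 | (1S)-1-[(1R,2R,3R,5S)-5-(acetyloxy)-2-formyl-3-hydroxy-1-methyl-3-(propan-2-yl)cyclopentyl]prop-2-en-1-yl benzoate | C=C[C@H](OC(=O)c1ccccc1)[C@@]2(C)[C@@H](OC(C)=O)C[C@@](O)(C(C)C)[C@@H]2C=O | intermediate
17 | 3-bromo-2-methylprop-1-ene (methallyl bromide) | C=C(C)CBr | starting material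
18 | (2-methylprop-2-en-1-yl)indium dibromide | C=C(C)C[In](Br)Br | intermediate
19 | (1S)-1-[(1R,2S,3R,5S)-5-(acetyloxy)-3-hydroxy-2-[(1S)-1-hydroxy-3-methylbut-3-en-1-yl]-1-methyl-3-(propan-2-yl)cyclopentyl]prop-2-en-1-yl benzoate | C=C[C@H](OC(=O)c1ccccc1)[C@@]2(C)[C@@H](OC(C)=O)C[C@@](O)(C(C)C)[C@@H]2[C@@H](O)CC(C)=C | intermediate
20 | (1S,3R,3aS,4S,8S,8aR)-1-(acetyloxy)-3,4-dihydroxy-6,8a-dimethyl-3-(propan-2-yl)-1,2,3,3a,4,5,8,8a-octahydroazulen-8-yl benzoate | O[C@H]1CC(C)=C[C@H](OC(=O)c2ccccc2)[C@@]2(C)[C@@H](OC(C)=O)C[C@@](O)(C(C)C)[C@H]12 | intermediate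
21 | angelic acid, (2Z)-2-methylbut-2-enoic acid | C/C=C(/C)C(=O)O | starting material
22 | (2Z)-2-methylbut-2-enoic 2,4,6-trichlorobenzoic anhydride | C/C=C(/C)C(=O)OC(=O)c1c(Cl)cc(Cl)cc1Cl | intermediate
23 | (1S,3R,3aS,4S,8S,8aR)-1-(acetyloxy)-8-(benzoyloxy)-3-hydroxy-6,8a-dimethyl-3-(propan-2-yl)-1,2,3,3a,4,5,8,8a-octahydroazulen-4-yl (2Z)-2-methylbut-2-enoate | C/C=C(/C)C(=O)O[C@H]1CC(C)=C[C@H](OC(=O)c2ccccc2)[C@@]2(C)[C@@H](OC(C)=O)C[C@@](O)(C(C)C)[C@H]12 | target

**Step count and risks**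
Total: 11 steps. Longest linear sequence: 11 steps (1 to 23); all other inputs are purchased.

Step 3 is the most likely to fail. The basic lithiodithiane may add 1,2 or deprotonate C8 (with loss of silanolate), and three stereocentres are set in one flask. The fallback sets out from enone 3 and returns at 10. A softer hydroxymethyl-anion reagent, (i-PrO)Me2SiCH2MgCl with CuI (cat.) in THF at −78 °C, is added 1,4, and the magnesium enolate is trapped as before with acrolein and then BzCl to give the silylmethyl ketone benzoate F1. Tamao oxidation (H2O2, KF, KHCO3, THF/MeOH) gives the hydroxymethyl ketone F2. Dess–Martin oxidation gives the formyl ketone F3. Thioacetalisation of the aldehyde only (propane-1,3-dithiol, Zn(OTf)2, CH2Cl2) then gives 10.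

Step 7 is the second risk. The ketone is hindered and carries a β-acetoxy group, so a secondary Grignard reagent may reduce or enolise it or attack the esters. The fallback sets out from 14 and returns at 15. Isopropenylmagnesium bromide with LaCl3·2LiCl (an sp2 nucleophile without β-hydrogens) is added from the same β face to give the isopropenyl carbinol F4. Its 1,1-disubstituted alkene is then reduced selectively over the monosubstituted vinyl group by hydrogen-atom-transfer hydrogenation (Mn(dpm)3 cat., PhSiH3, t-BuOOH, i-PrOH), which gives 15.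

Step 9 is the third risk. The β-hydroxy aldehyde 16 can undergo retro-aldol or dehydration, and the C1 configuration rests on chelation control. The fallback sets out from 19 and returns at 20. The unseparated 19 and its C1 epimer, the (1R)-carbinol diene F5, are taken through the metathesis of step 10 to give 20 together with the (4R)-epimeric bicyclic alcohol F6. The mixture is oxidised with Dess–Martin periodinane to the single C1 ketone F7. Reduction with Me4NBH(OAc)3 in MeCN/AcOH at −20 °C follows; in the ring, the acetoxyborohydride bound to the C9 oxygen can reach only the α face of C1, which returns 20.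

**Further compounds**
F1 | step 3 | (1S)-1-[(1S,2R,3R)-3-[(tert-butyldimethylsilyl)oxy]-2-{[dimethyl(propan-2-yloxy)silyl]methyl}-1-methyl-5-oxocyclopentyl]prop-2-en-1-yl benzoate | C=C[C@H](OC(=O)c1ccccc1)[C@@]2(C)C(=O)C[C@@H](O[Si](C)(C)C(C)(C)C)[C@@H]2C[Si](C)(C)OC(C)C
F2 | step 3 | (1S)-1-[(1S,2S,3R)-3-[(tert-butyldimethylsilyl)oxy]-2-(hydroxymethyl)-1-methyl-5-oxocyclopentyl]prop-2-en-1-yl benzoate | C=C[C@H](OC(=O)c1ccccc1)[C@@]2(C)C(=O)C[C@@H](O[Si](C)(C)C(C)(C)C)[C@@H]2CO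
F3 | step 3 | (1S)-1-[(1S,2R,3R)-3-[(tert-butyldimethylsilyl)oxy]-2-formyl-1-methyl-5-oxocyclopentyl]prop-2-en-1-yl benzoate | C=C[C@H](OC(=O)c1ccccc1)[C@@]2(C)C(=O)C[C@@H](O[Si](C)(C)C(C)(C)C)[C@@H]2C=O
F4 | step 7 | (1S)-1-[(1R,2R,3S,5S)-5-(acetyloxy)-2-(1,3-dithian-2-yl)-3-hydroxy-1-methyl-3-(prop-1-en-2-yl)cyclopentyl]prop-2-en-1-yl benzoate | C=C[C@H](OC(=O)c1ccccc1)[C@@]2(C)[C@@H](OC(C)=O)C[C@@](O)(C(C)=C)[C@@H]2C3SCCCS3
F5 | step 9 | (1S)-1-[(1R,2S,3R,5S)-5-(acetyloxy)-3-hydroxy-2-[(1R)-1-hydroxy-3-methylbut-3-en-1-yl]-1-methyl-3-(propan-2-yl)cyclopentyl]prop-2-en-1-yl benzoate | C=C[C@H](OC(=O)c1ccccc1)[C@@]2(C)[C@@H](OC(C)=O)C[C@@](O)(C(C)C)[C@@H]2[C@H](O)CC(C)=C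
F6 | step 9 | (1S,3R,3aS,4R,8S,8aR)-1-(acetyloxy)-3,4-dihydroxy-6,8a-dimethyl-3-(propan-2-yl)-1,2,3,3a,4,5,8,8a-octahydroazulen-8-yl benzoate | O[C@@H]1CC(C)=C[C@H](OC(=O)c2ccccc2)[C@@]2(C)[C@@H](OC(C)=O)C[C@@](O)(C(C)C)[C@H]12
F7 | step 9 | (1S,3R,3aR,8S,8aR)-1-(acetyloxy)-3-hydroxy-6,8a-dimethyl-4-oxo-3-(propan-2-yl)-1,2,3,3a,4,5,8,8a-octahydroazulen-8-yl benzoate | O=C1CC(C)=C[C@H](OC(=O)c2ccccc2)[C@@]2(C)[C@@H](OC(C)=O)C[C@@](O)(C(C)C)[C@H]12
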